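**Retrosynthetic overview**
- Target ⇒ pyran-fused dienone: the last ring (C5–C6) closes when the primary CH2 of the C6–C7–C8 bridge moves from the enol-ether oxygen to the neighbouring ring carbon (iodide-catalysed O→C 1,3-shift).
- ⇒ dearomatisation by para-Claisen delivery of prenyl to the chroman ring-fusion carbon (sets C1; C5 then follows from it), after C-alkylation of the last free aromatic CH with (R)-lavandulyl triflate.
- ⇒ key C8–C1 bond (gem-dimethyl carbon to the future bridgehead) by electrochemical cobalt-hydride hydroarylation of an aryl (S)-lavandulyl ether.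
- ⇒ Mitsunobu etherification of 2,3′,4,6-tetrahydroxybenzophenone (phloroglucinol + 3-hydroxybenzonitrile) with (S)-lavandulol.
- Ring order: arene (bought) → chroman → dearomatised dienone → bicyclo[3.3.1]nonane; C7 and the side-chain centre are bought as (S)- and (R)-lavandulol.

Assumption: (R)- and (S)-lavandulol are both purchasable enantiopure; chroman numbering is used for 6–13 and target numbering for 14–16.

**Step 1**
Reactants: 1 phloroglucinol; 2 3-hydroxybenzonitrile
Product: 3 (3-hydroxyphenyl)(2,4,6-trihydroxyphenyl)methanone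
Conditions: ZnCl2, HCl (g), Et2O, 0 °C; then H2O, 100 °C
Reagents that add atoms: water, O
Why: Houben–Hoesch acylation, in which the nitrilium salt acylates the electron-rich triol once (the ketiminium product is deactivated) and hydrolysis gives the ketone; no stereocentre is formed.

**Step 2**
Reactants: 3 (3-hydroxyphenyl)(2,4,6-trihydroxyphenyl)methanone; 4 (S)-lavandulol
Product: 5 [2,6-dihydroxy-4-{[(2S)-5-methyl-2-(prop-1-en-2-yl)hex-4-en-1-yl]oxy}phenyl](3-hydroxyphenyl)methanone
Conditions: PPh3, DIAD, THF, 0 °C → rt (3 in 1.3-fold excess)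
Reagents that add atoms: none
Why: Mitsunobu etherification alkylates the most acidic phenol, the 4-OH para to the ketone (the 2,6-OH are chelated and hindered, the 3′-OH is a weaker acid), and the stereocentre of 4 is not at the reacting carbon.

**Step 3**
Reactants: 5 aryl (S)-lavandulyl ether
Product: 6 [(3S)-5,7-dihydroxy-4,4-dimethyl-3-(3-methylbut-2-en-1-yl)-3,4-dihydro-2H-chromen-6-yl](3-hydroxyphenyl)methanone
Conditions: achiral Co(salen) (5 mol%), nBu4NPF6, HFIP/CH2Cl2 1:4, undivided cell, graphite(+)/Pt(−), 2 mA, rt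
Reagents that add atoms: none
Why: Proposed new method: silane-free paired-electrolysis MHAT/radical-polar-crossover hydroarylation, in which cathodic Co(I) is protonated to Co(III)–H, this transfers H• only to the 1,1-disubstituted alkene (the trisubstituted prenyl alkene is far slower), the tertiary radical is held as alkyl–Co(III) and oxidised at the anode to an alkyl–Co(IV) cation equivalent that the flanking ring CH attacks (six-membered Friedel–Crafts closure, both ortho positions being equivalent), and the released proton restarts the cycle without touching the C3 stereocentre; closest known reactions are Co(salen)/N-fluoropyridinium/silane hydroarylation and cobalt-electrocatalytic HAT.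

**Step 4**
Reactants: 7 (R)-lavandulol
Product: 8 (2R)-5-methyl-2-(prop-1-en-2-yl)hex-4-en-1-yl trifluoromethanesulfonate
Conditions: Tf2O, 2,6-lutidine, CH2Cl2, −78 °C (used cold without purification)
Reagents that add atoms: trifluoromethanesulfonic anhydride (Tf2O), O=S(=O)(OS(=O)(=O)C(F)(F)F)C(F)(F)F
Why: O-sulfonylation of a primary alcohol with a hindered base at low temperature gives the triflate without ionisation, so the adjacent stereocentre is kept.

**Step 5**
Reactants: 6 (3S)-chroman triol; 8 (R)-lavandulyl triflate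
Product: 10 [(3S)-5,7-dihydroxy-4,4-dimethyl-3-(3-methylbut-2-en-1-yl)-8-[(2S)-5-methyl-2-(prop-1-en-2-yl)hex-4-en-1-yl]-3,4-dihydro-2H-chromen-6-yl]{3-[tri(propan-2-yl)silyloxy]phenyl}methanone, via 3′-O-TIPS chroman 9 (not isolated)
Conditions: LiHMDS (3 equiv), PhMe/THF, −78 °C; TIPSCl (1 equiv), 0 °C; 8 (1.1 equiv), −78 → 0 °C; AcOH
Reagents that add atoms: chlorotri(propan-2-yl)silane (TIPSCl), CC(C)[Si](Cl)(C(C)C)C(C)C
Why: The least delocalised, unhindered 3′-phenoxide of the trilithium salt is silylated first, and the remaining dilithium phenoxide is then C-alkylated (SN2) at C8, the only free ring CH, as lithium acylphloroglucinolates in toluene favour C- over O-alkylation; the stereocentre of 8 is not at the reacting carbon.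

**Step 6**
Reactants: 10 8-lavandulyl chroman
Product: 13 (3S,4aS)-5-hydroxy-4,4-dimethyl-3,4a-bis(3-methylbut-2-en-1-yl)-8-[(2S)-5-methyl-2-(prop-1-en-2-yl)hex-4-en-1-yl]-6-{3-[tri(propan-2-yl)silyloxy]benzoyl}-2,3,4,4a-tetrahydro-7H-chromen-7-one, via 7-O-prenyl ether 11 (not isolated), via ortho-dienone 12 (not isolated)
Conditions: prenyl bromide, K2CO3, acetone, 50 °C; then PhMe, 110 °C
Reagents that add atoms: prenyl bromide (1-bromo-3-methylbut-2-ene), CC(C)=CCBr
Why: Williamson O-alkylation takes the 7-OH (the 5-OH is chelated and buttressed by the peri gem-dimethyl group) and the ether then undergoes an aromatic para-Claisen rearrangement (Claisen then Cope, both ortho positions blocked) that puts a normal prenyl group on C4a, where the C3 prenyl group shields its own face directly or through the pseudo-axial C4 methyl, so the new quaternary centre forms trans to it (4aS, the C1 configuration of the target).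

**Step 7**
Reactants: 13 pyran-fused dienone
Product: 16 (1R,5R,7R)-4-hydroxy-3-(3-hydroxybenzoyl)-8,8-dimethyl-1,7-bis(3-methylbut-2-en-1-yl)-5-[(2S)-5-methyl-2-(prop-1-en-2-yl)hex-4-en-1-yl]bicyclo[3.3.1]non-3-ene-2,9-dione, via ring-opened primary iodide 14 (not isolated), via 3′-O-TIPS target 15 (not isolated)
Conditions: LiI (1 equiv), DMF, 100 °C; then TBAF/AcOH 1:1, THF, 0 °C
Reagents that add atoms: none
Why: Proposed new method: iodide-catalysed O→C 1,3-alkyl transposition, in which iodide opens the vinylogous ester by SN2 at the primary O–CH2 carbon (as in LiI dealkylation of esters), the tethered iodide re-alkylates the acyl-trione anion either at oxygen (reopened again) or irreversibly at the lavandulyl-bearing carbon (C-alkylation as in step 5), and because the chain hangs from one face of the first quaternary centre it can only reach the same face, so C5 is set by C1 before buffered fluoride removes the silyl group; closest known reaction is the LiI-catalysed O→N alkyl migration of 2-alkoxypyridines.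

**Compound list**
1 | phloroglucinol | Oc1cc(O)cc(O)c1 | starting material
2 | 3-hydroxybenzonitrile | N#Cc1cccc(O)c1 | starting material
3 | (3-hydroxyphenyl)(2,4,6-trihydroxyphenyl)methanone | O=C(c1cccc(O)c1)c1c(O)cc(O)cc1O | intermediate
4 | (S)-lavandulol, (2S)-5-methyl-2-(prop-1-en-2-yl)hex-4-en-1-ol | OC[C@@H](CC=C(C)C)C(C)=C | starting material
5 | [2,6-dihydroxy-4-{[(2S)-5-methyl-2-(prop-1-en-2-yl)hex-4-en-1-yl]oxy}phenyl](3-hydroxyphenyl)methanone | O=C(c1cccc(O)c1)c1c(O)cc(OC[C@@H](CC=C(C)C)C(C)=C)cc1O | intermediate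
6 | [(3S)-5,7-dihydroxy-4,4-dimethyl-3-(3-methylbut-2-en-1-yl)-3,4-dihydro-2H-chromen-6-yl](3-hydroxyphenyl)methanone | O=C(c1cccc(O)c1)c1c(O)cc2OC[C@@H](CC=C(C)C)C(C)(C)c2c1O | intermediate
7 | (R)-lavandulol, (2R)-5-methyl-2-(prop-1-en-2-yl)hex-4-en-1-ol | OC[C@H](CC=C(C)C)C(C)=C | starting material
8 | (2R)-5-methyl-2-(prop-1-en-2-yl)hex-4-en-1-yl trifluoromethanesulfonate | O=S(=O)(OC[C@H](CC=C(C)C)C(C)=C)C(F)(F)F | intermediate
9 | 3′-O-TIPS ether of 6 | O=C(c1cccc(O[Si](C(C)C)(C(C)C)C(C)C)c1)c1c(O)cc2OC[C@@H](CC=C(C)C)C(C)(C)c2c1O | intermediate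
10 | [(3S)-5,7-dihydroxy-4,4-dimethyl-3-(3-methylbut-2-en-1-yl)-8-[(2S)-5-methyl-2-(prop-1-en-2-yl)hex-4-en-1-yl]-3,4-dihydro-2H-chromen-6-yl]{3-[tri(propan-2-yl)silyloxy]phenyl}methanone | O=C(c1cccc(O[Si](C(C)C)(C(C)C)C(C)C)c1)c1c(O)c(C[C@H](CC=C(C)C)C(C)=C)c2OC[C@@H](CC=C(C)C)C(C)(C)c2c1O | intermediate
11 | 7-O-(3-methylbut-2-en-1-yl) ether of 10 | O=C(c1cccc(O[Si](C(C)C)(C(C)C)C(C)C)c1)c1c(OCC=C(C)C)c(C[C@H](CC=C(C)C)C(C)=C)c2OC[C@@H](CC=C(C)C)C(C)(C)c2c1O | intermediate
12 | ortho-dienone: (3S)-5-hydroxy-4,4-dimethyl-3-(3-methylbut-2-en-1-yl)-8-(2-methylbut-3-en-2-yl)-8-[(2S)-lavandulyl]-6-{3-[tri(propan-2-yl)silyloxy]benzoyl}-3,4-dihydro-2H-chromen-7(8H)-one, both C8 epimers | O=C(c1cccc(O[Si](C(C)C)(C(C)C)C(C)C)c1)C1=C(O)C2=C(OC[C@@H](CC=C(C)C)C2(C)C)C(C[C@H](CC=C(C)C)C(C)=C)(C(C)(C)C=C)C1=O | intermediate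
13 | (3S,4aS)-5-hydroxy-4,4-dimethyl-3,4a-bis(3-methylbut-2-en-1-yl)-8-[(2S)-5-methyl-2-(prop-1-en-2-yl)hex-4-en-1-yl]-6-{3-[tri(propan-2-yl)silyloxy]benzoyl}-2,3,4,4a-tetrahydro-7H-chromen-7-one (4a-prenyl trans to 3-prenyl) | O=C(c1cccc(O[Si](C(C)C)(C(C)C)C(C)C)c1)C1=C(O)[C@@]2(CC=C(C)C)C(=C(C[C@H](CC=C(C)C)C(C)=C)C1=O)OC[C@@H](CC=C(C)C)C2(C)C | intermediate
14 | (4R)-3,5-dihydroxy-4-[(3S)-4-iodo-2-methyl-3-(3-methylbut-2-en-1-yl)butan-2-yl]-4-(3-methylbut-2-en-1-yl)-6-[(2S)-5-methyl-2-(prop-1-en-2-yl)hex-4-en-1-yl]-2-{3-[tri(propan-2-yl)silyloxy]benzoyl}cyclohexa-2,5-dien-1-one | O=C(c1cccc(O[Si](C(C)C)(C(C)C)C(C)C)c1)C1=C(O)[C@](CC=C(C)C)(C(C)(C)[C@@H](CI)CC=C(C)C)C(O)=C(C[C@H](CC=C(C)C)C(C)=C)C1=O | intermediate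
15 | 3′-O-TIPS ether of 16 | C=C(C)[C@@H](CC=C(C)C)C[C@@]12C[C@@H](CC=C(C)C)C(C)(C)[C@@](CC=C(C)C)(C(=O)C(C(=O)c3cccc(O[Si](C(C)C)(C(C)C)C(C)C)c3)=C1O)C2=O | intermediate
16 | (1R,5R,7R)-4-hydroxy-3-(3-hydroxybenzoyl)-8,8-dimethyl-1,7-bis(3-methylbut-2-en-1-yl)-5-[(2S)-5-methyl-2-(prop-1-en-2-yl)hex-4-en-1-yl]bicyclo[3.3.1]non-3-ene-2,9-dione | C=C(C)[C@@H](CC=C(C)C)C[C@@]12C[C@@H](CC=C(C)C)C(C)(C)[C@@](CC=C(C)C)(C(=O)C(C(=O)c3cccc(O)c3)=C1O)C2=O | target

**Step count and risks**
Total step count: 7. Longest linear sequence: 6 (steps 1, 2, 3, 5, 6, 7); step 4 is a one-step branch.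

Step 3 is the first likely failure: the electrochemical hydroarylation is unproven, and hydrogen evolution, alkene reduction or phenol oxidation could outrun the radical-polar crossover. The fallback uses known chemistry and sets out from 5. Cobalt-catalysed HAT hydrochlorination (Co(II)/salen-type ligand, PhSiH3, TsCl, EtOH) adds HCl to the isopropenyl group only and gives [4-{[(2R)-2-(2-chloropropan-2-yl)-5-methylhex-4-en-1-yl]oxy}-2,6-dihydroxyphenyl](3-hydroxyphenyl)methanone F1. Ionising this tertiary chloride in HFIP at 40 °C closes the ring by intramolecular Friedel–Crafts alkylation and comes back to the route at 6.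

Step 6 is the second: it decides both bridgehead configurations, and it can fail through O5 instead of O7 alkylation, a sluggish Cope shift onto the congested C4a, or poor face selectivity. The fallback sets out from 10. O-Allylation (allyl bromide, K2CO3, acetone) gives the 7-O-allyl ether of 10 F2. Its para-Claisen rearrangement, with a smaller migrating group (N,N-diethylaniline, 140–160 °C), gives the (3S,4aS)-4a-allyl analogue of 13 F3. Cross-metathesis with 2-methylbut-2-ene (Grubbs II) turns allyl into prenyl and comes back to the route at 13.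

Step 7 is the third: the iodide-catalysed transposition is unproven, and it could stall at the vinylogous ester, close onto the aroyl-bearing carbon, or lose the O-prenyl ether to iodide if 13 reverts thermally. The fallback uses known reactions stepwise and sets out from 13. TMSI (from TMSCl/NaI, MeCN, 0 °C) cleaves the vinylogous alkyl ether to the primary iodide 14, which is now isolated. Its dilithium salt (LiHMDS, PhMe/THF, −78 → 40 °C) is C-alkylated intramolecularly under the conditions of step 5 and comes back to the route at 15, which buffered TBAF converts to 16. This fallback makes no compound outside the list (F0).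

**Further compounds**
F1 | step 3 | [4-{[(2R)-2-(2-chloropropan-2-yl)-5-methylhex-4-en-1-yl]oxy}-2,6-dihydroxyphenyl](3-hydroxyphenyl)methanone | O=C(c1cccc(O)c1)c1c(O)cc(OC[C@@H](CC=C(C)C)C(C)(C)Cl)cc1O
F2 | step 6 | 7-O-allyl ether of 10 | O=C(c1cccc(O[Si](C(C)C)(C(C)C)C(C)C)c1)c1c(OCC=C)c(C[C@H](CC=C(C)C)C(C)=C)c2OC[C@@H](CC=C(C)C)C(C)(C)c2c1O
F3 | step 6 | (3S,4aS)-4a-allyl analogue of 13 | O=C(c1cccc(O[Si](C(C)C)(C(C)C)C(C)C)c1)C1=C(O)[C@@]2(CC=C)C(=C(C[C@H](CC=C(C)C)C(C)=C)C1=O)OC[C@@H](CC=C(C)C)C2(C)C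
F0 | step 7 | none | none
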